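## Analysis of the target

The target is an unsymmetrical biflavone: two 2-arylchromen-4-ones joined by one aryl–aryl bond between C8 of a 5,7-dihydroxy-4'-methoxyflavone (unprimed half, the skeleton of acacetin 1) and C6'' of a 5'',7'',4'''-trihydroxyflavone (double-primed half). It has no stereogenic carbon. The only stereochemical element is the C8–C6'' axis, flanked by four oxygen-bearing carbons (C7, C8a, C5'', C7''), which will rotate slowly but is specified without a descriptor. Sensitive groups are the five phenols (two chelated to the C4 and C4'' carbonyls), the single methyl ether on ring B of the unprimed half, which must survive the final unmasking, and the two pyranones, which do not tolerate organolithium reagents or hot hydroxide. The synthesis is hard for three reasons: the halves differ only in one O-methyl group and in the position of the link, so no dimerisation can be used; C6'' and C8'' of a 5,7-dioxygenated flavone are hard to tell apart; and the biaryl bond is tetra-ortho-substituted. The strategy rests on ring A of the double-primed half: C8a'' carries the ring oxygen O1'', its neighbour C4a'' carries the acyl carbon C4'', and C4a'' sits beside the oxygenated C5''. That is the pattern left when an aryne C4a''≡C8a'' takes up an oxygen and an acyl carbon in one event, with the C5'' oxygen deciding which end receives which. Because C6'' is para to C8a'', the ring before the aryne stage is a 4-aryl-3,5-dialkoxyphenol with a local mirror plane, and the C6''/C8'' question disappears.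

## Retrosynthetic reasoning

20 from 19: the five O–benzyl bonds are cut last. Benzyl is chosen for every masked oxygen, including O5, because a Lewis acid with a cation scavenger removes it at low temperature without touching the one aryl methyl ether that belongs to the target. A methyl ether at C5 would cost an extra step on 1 and would force the last step to cleave one methyl ether beside another.

19 from 17: the O1''–C2'' bond is cut, which opens the double-primed pyranone to an ortho-hydroxyaryl ynone. The forward closure must be 6-endo and not 5-exo; running it through an amine adduct (18) guarantees that.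

17 from 12 and 15: the two bonds that tie the three-carbon unit and ring B'' to ring A'' are cut together, O1''–C8a'' and C4''–C4a''. Cutting here leaves on one side an intact flavone carrying a simple aryne precursor and on the other a small propiolic acid. It also avoids a Friedel–Crafts acylation on a ring loaded with benzyl ethers. The forward step must generate aryne 16 from 12, direct the carboxylate oxygen to C8a'', and transfer the acyl group to C4a'' before the aryl anion is protonated.

15 from 13: the C–CO2H bond is cut; the forward step is carboxylation of the acetylide 14.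

12 from 11, 10 and 9: the O–triflyl, C–Si and C–Br bonds are removed in turn, back to phenol 9. Both positions ortho to the hydroxyl of 9 are equivalent, so the silyl group can be placed without a regiochemical decision. The C–Si bond has to be made by transition-metal catalysis and not through an aryllithium, because the pyranone is present.

9 from 8, and 8 from 3 and 7: the C8–C6'' bond is cut. It is made early, while the double-primed half is still a locally symmetric trioxygenated benzene, so the only regiochemistry to control is on the unprimed half, where C8 is the natural site of halogenation once both hydroxyls are alkylated. The forward coupling must join two di-ortho-oxygenated partners; all four ortho substituents are oxygen functions, not alkyl groups, which keeps it within reach of a hindered-biaryl catalyst.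

3 from 2 and 1: the C8–I bond and the two benzyl ethers are removed, back to acacetin 1, which supplies the whole unprimed half with its methyl ether in place.

7 from 5 and 4: the C–B bond is cut back to silyl ether 5 (through aryllithium 6) and then to commercial phenol 4. The position between the two benzyloxy groups is the one a directed metalation reaches, and the bulky silyl ether keeps the base away from its own ortho positions.

## Alternatives that were turned down

Alternative 1: Ring A of the unprimed half is cut at C8–C8a and C6–C7 (C4a–C8a closes in the same cascade), back to 3-ethoxycyclobut-2-en-1-one A2 and the flavone-bound siloxyalkyne A3. On heating, A2 opens to a vinylketene, which adds to the alkyne of A3; four-electron ring opening and six-electron closure then give the phenol A1, in which the three ring oxygens are differentiated (free hydroxyl on C8a, silyl ether on C7, ethyl ether on C5).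
- For: the crowded C8–C6'' bond is never made by cross-coupling, because it starts as an unhindered aryl–alkyne bond and the ring is grown around it. On this point it is stronger than the chosen route, which relies on a tetra-ortho coupling.
- Against: A1 still lacks C4, C3, C2 and ring B of the unprimed half. C4a must then be acylated in competition with C6, and the pyranone built by aroylation, rearrangement and cyclisation, five or six further steps. A3 requires C6''-selective functionalisation of a 5,7-dioxygenated flavone and a siloxyalkyne, normally made from an ester with strong base, beside a pyranone. The ethyl ether on C5 needs a cleavage that must spare the 4'-methyl ether.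
- Comparison: the chosen strategy offers a key step that installs the whole C3–ring B unit with its regiochemistry fixed and leaves only two steps to the target.

Alternative 2: Ring A of the double-primed half is cut at C8''–C8a'' and C5''–C4a'', back to the flavon-8-yl-substituted bis(silyloxy)diene A5 and the bromopyranone A6. They would combine by cycloaddition (or a stepwise Lewis-acid-mediated Michael–aldol sequence), and loss of HBr and methanol would aromatise the ring to A4.
- For: it is the most convergent plan. Rings B and C of the double-primed half arrive intact in A6, the aryl group sits on the central diene carbon so C6'' is unambiguous, and A4 emerges with both ring A'' hydroxyls free. On convergence it is stronger than the chosen route.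
- Against: A5 is a tetrasubstituted ketene acetal carrying a bulky flavonyl group on C2, which twists the diene out of the reactive s-cis form. Its β-ketoester precursor needs an α-arylation by the hindered 8-iodoflavone 3, and the double enolisation needs a strong amide base beside a pyranone. A6 is a poor dienophile, a vinylogous ester with aromatic character whose reacting carbons bear bromine and oxygen. Hydrolysis of the diene would compete.
- Comparison: both plans carry their risk in one step, but the chosen one reaches its key precursor by robust reactions, and its key step has a close analogy on simpler arynes.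

Alternative 3: The unprimed pyranone is cut at O1–C8a, back to the 2-fluoroaryl 1,3-diketone A8. Carbonate base would form the enolate, whose oxygen displaces fluoride ortho to the aroyl group to give the protected biflavone A7.
- For: the displacement is activated by the ortho carbonyl, is not disturbed electronically by the meta alkoxy groups, and has no regiochemical ambiguity. As a key step it is more reliable than the aryne insertion.
- Against: it forms one bond and builds no carbon skeleton. The hard problems move to earlier steps: a biaryl coupling next to fluorine, C6''-selective functionalisation of the other flavone, a fluorinated trioxygenated benzene as starting material, and a diketone synthesis with strong base beside a pyranone. Neither half can be taken intact from 1, so the count is longer.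
- Comparison: the chosen strategy gives two skeletal bonds in the key step and uses 1 unchanged as one half.

Key step: step 11

Assumption: the target is specified without a descriptor for the C8–C6'' axis, so the route aims at the racemate and attempts no axial control.

## Route

Step 1
Reactants: 1 acacetin (5,7-dihydroxy-2-(4-methoxyphenyl)-4H-chromen-4-one)
Product: 2 5,7-bis(benzyloxy)-2-(4-methoxyphenyl)-4H-chromen-4-one
Conditions: BnBr (3 equiv), K2CO3, Bu4NI (cat.), DMF, 80 °C
Reagents that add atoms: benzyl bromide, BrCc1ccccc1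
Why: Williamson etherification; the 7-hydroxyl reacts first and the chelated 5-hydroxyl follows with excess halide and heat, so both are masked in one operation while the 4'-methyl ether is untouched.

Step 2
Reactants: 2 5,7-bis(benzyloxy)-2-(4-methoxyphenyl)-4H-chromen-4-one
Product: 3 5,7-bis(benzyloxy)-8-iodo-2-(4-methoxyphenyl)-4H-chromen-4-one
Conditions: I2, CF3CO2Ag, CH2Cl2, 0 °C to rt
Reagents that add atoms: iodine, II
Why: Electrophilic aromatic iodination by the acyl hypoiodite formed in the flask; fully O-alkylated 5,7-dioxygenated flavones are attacked at C8 (para to O5, ortho to O7), and C6 is additionally hemmed in by two benzyloxy groups.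

Step 3
Reactants: 4 3,5-bis(benzyloxy)phenol
Product: 5 [3,5-bis(benzyloxy)phenoxy]tri(propan-2-yl)silane
Conditions: iPr3SiCl, imidazole, DMF, rt
Reagents that add atoms: chlorotri(propan-2-yl)silane, CC(C)[Si](Cl)(C(C)C)C(C)C
Why: Standard silylation of a phenol; the bulky silyl ether masks the acidic proton and does not coordinate lithium, which sets up the next step.

Step 4
Reactants: 5 [3,5-bis(benzyloxy)phenoxy]tri(propan-2-yl)silane
Product: 7 {3,5-bis(benzyloxy)-4-(4,4,5,5-tetramethyl-1,3,2-dioxaborolan-2-yl)phenoxy}tri(propan-2-yl)silane, via aryllithium 6 (not isolated)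
Conditions: n-BuLi, THF, 0 °C; then iPrOBpin, −78 °C to rt
Reagents that add atoms: 2-isopropoxy-4,4,5,5-tetramethyl-1,3,2-dioxaborolane, CC(C)OB1OC(C)(C)C(C)(C)O1
Why: Directed ortho-metalation at the position flanked by two coordinating benzyloxy groups, the most acidic ring C–H, followed by borylation of aryllithium 6; the hindered silyl ether does not direct the base to its own ortho positions.

Step 5
Reactants: 3 5,7-bis(benzyloxy)-8-iodo-2-(4-methoxyphenyl)-4H-chromen-4-one; 7 {3,5-bis(benzyloxy)-4-(4,4,5,5-tetramethyl-1,3,2-dioxaborolan-2-yl)phenoxy}tri(propan-2-yl)silane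
Product: 8 5,7-bis(benzyloxy)-8-{2,6-bis(benzyloxy)-4-[tri(propan-2-yl)silyloxy]phenyl}-2-(4-methoxyphenyl)-4H-chromen-4-one
Conditions: Pd(OAc)2 (10 mol %), SPhos (20 mol %), K3PO4, toluene/H2O 10:1, 100 °C, 7 in excess
Reagents that add atoms: none
Why: Suzuki–Miyaura coupling; the bulky electron-rich biarylphosphine is suited to tetra-ortho-substituted biaryls, and here all four ortho groups are oxygen substituents, which are smaller than alkyl groups.

Step 6
Reactants: 8 5,7-bis(benzyloxy)-8-{2,6-bis(benzyloxy)-4-[tri(propan-2-yl)silyloxy]phenyl}-2-(4-methoxyphenyl)-4H-chromen-4-one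
Product: 9 5,7-bis(benzyloxy)-8-[2,6-bis(benzyloxy)-4-hydroxyphenyl]-2-(4-methoxyphenyl)-4H-chromen-4-one
Conditions: Bu4NF, THF, 0 °C; aq. NH4Cl
Reagents that add atoms: none
Why: Fluoride cleavage of the aryl silyl ether; benzyl ethers and the pyranone are inert under these conditions.

Step 7
Reactants: 9 5,7-bis(benzyloxy)-8-[2,6-bis(benzyloxy)-4-hydroxyphenyl]-2-(4-methoxyphenyl)-4H-chromen-4-one
Product: 10 5,7-bis(benzyloxy)-8-[2,6-bis(benzyloxy)-3-bromo-4-hydroxyphenyl]-2-(4-methoxyphenyl)-4H-chromen-4-one
Conditions: NBS (1.0 equiv), CH2Cl2, −78 to −40 °C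
Reagents that add atoms: N-bromosuccinimide, O=C1CCC(=O)N1Br
Why: Electrophilic bromination ortho to the free hydroxyl of the most electron-rich ring (three oxygen donors, no acyl group); the two ortho positions are equivalent, and one equivalent at low temperature limits dibromination and attack on the flavone.

Step 8
Reactants: 10 5,7-bis(benzyloxy)-8-[2,6-bis(benzyloxy)-3-bromo-4-hydroxyphenyl]-2-(4-methoxyphenyl)-4H-chromen-4-one
Product: 11 5,7-bis(benzyloxy)-8-[2,6-bis(benzyloxy)-4-hydroxy-3-(trimethylsilyl)phenyl]-2-(4-methoxyphenyl)-4H-chromen-4-one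
Conditions: Me3SiSiMe3, Pd2(dba)3 (5 mol %), 2-(di-tert-butylphosphino)biphenyl, KF, H2O, DMPU, 100 °C
Reagents that add atoms: hexamethyldisilane, C[Si](C)(C)[Si](C)(C)C
Why: Palladium-catalysed silylation of an aryl bromide with a disilane (oxidative addition, fluoride-assisted Si–Si transmetalation, C–Si reductive elimination); it forms the C–Si bond without an aryllithium, so the pyranone is not attacked.

Step 9
Reactants: 11 5,7-bis(benzyloxy)-8-[2,6-bis(benzyloxy)-4-hydroxy-3-(trimethylsilyl)phenyl]-2-(4-methoxyphenyl)-4H-chromen-4-one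
Product: 12 3,5-bis(benzyloxy)-4-[5,7-bis(benzyloxy)-2-(4-methoxyphenyl)-4-oxo-4H-chromen-8-yl]-2-(trimethylsilyl)phenyl trifluoromethanesulfonate
Conditions: PhNTf2, Et3N, DMAP (cat.), CH2Cl2, 0 °C to rt
Reagents that add atoms: N-phenylbis(trifluoromethanesulfonimide), O=S(=O)(N(c1ccccc1)S(=O)(=O)C(F)(F)F)C(F)(F)F
Why: O-sulfonylation of the phenol; the imide reagent is mild enough not to activate the pyranone carbonyl, as the anhydride could, and the fluoride-free, weakly basic medium leaves the C–Si bond intact.

Step 10
Reactants: 13 1-(benzyloxy)-4-ethynylbenzene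
Product: 15 3-[4-(benzyloxy)phenyl]prop-2-ynoic acid, via lithium acetylide 14 (not isolated)
Conditions: n-BuLi, THF, −78 °C; CO2; then aq. HCl
Reagents that add atoms: carbon dioxide, O=C=O
Why: Deprotonation of the terminal alkyne and carboxylation of acetylide 14, a standard route to arylpropiolic acids.

Step 11
Reactants: 12 3,5-bis(benzyloxy)-4-[5,7-bis(benzyloxy)-2-(4-methoxyphenyl)-4-oxo-4H-chromen-8-yl]-2-(trimethylsilyl)phenyl trifluoromethanesulfonate; 15 3-[4-(benzyloxy)phenyl]prop-2-ynoic acid
Product: 17 1-{2,4-bis(benzyloxy)-3-[5,7-bis(benzyloxy)-2-(4-methoxyphenyl)-4-oxo-4H-chromen-8-yl]-6-hydroxyphenyl}-3-[4-(benzyloxy)phenyl]prop-2-yn-1-one, via aryne 16 (not isolated)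
Conditions: 15 (2 equiv), CsF (5 equiv), THF, sealed tube, 125 °C; aq. NH4Cl
Reagents that add atoms: none
Why: Fluoride attacks silicon of 12 and triflate leaves, giving aryne 16 slowly because CsF is sparingly soluble in THF, so the aryne always meets an excess of the carboxylate of 15. The carboxylate oxygen adds to C8a'', the aryne carbon remote from the C5'' benzyloxy group: that inductively withdrawing substituent makes C8a'' the more electrophilic end and places the developing carbanion on C4a'' beside the C–O bond, and C8a'' is also the less hindered end, with only C8''–H on its other side. The C4a'' carbanion lies in the ring plane next to the new aryl ester and adds to its carbonyl through a four-membered alkoxide, which opens with cleavage of the acyl–oxygen bond, so the acyl group ends on C4a'' and the phenoxide on C8a''; work-up gives 17. The closest known reaction type is the insertion of arynes into the C–O bond of carboxylic acids, arylpropiolic acids among them, to give ortho-hydroxyaryl ketones. No ring is closed and no stereocentre is formed; the biaryl axis stays racemic. The step needs regioselective O-attack (secured by the C5'' alkoxy group), acyl transfer faster than protonation of the aryl anion (favoured by heat, a weakly polar aprotic solvent and the small, electrophilic ynoate carbonyl) and attack at the carbonyl, not the alkyne terminus (the linear alkyne holds its far carbon out of reach of the in-plane carbanion).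

Step 12
Reactants: 17 1-{2,4-bis(benzyloxy)-3-[5,7-bis(benzyloxy)-2-(4-methoxyphenyl)-4-oxo-4H-chromen-8-yl]-6-hydroxyphenyl}-3-[4-(benzyloxy)phenyl]prop-2-yn-1-one
Product: 19 5,7-bis(benzyloxy)-8-{5,7-bis(benzyloxy)-2-[4-(benzyloxy)phenyl]-4-oxo-4H-chromen-6-yl}-2-(4-methoxyphenyl)-4H-chromen-4-one, via enaminone 18 (not isolated)
Conditions: Et2NH, EtOH/THF, 60 °C
Reagents that add atoms: none
Why: Conjugate addition of the amine to the ynone gives enaminone 18; the phenol then adds to the same β-carbon and the amine is expelled, so the O1''–C2'' bond forms in the 6-endo sense only and the 5-exo aurone pathway is closed off.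

Step 13
Reactants: 19 5,7-bis(benzyloxy)-8-{5,7-bis(benzyloxy)-2-[4-(benzyloxy)phenyl]-4-oxo-4H-chromen-6-yl}-2-(4-methoxyphenyl)-4H-chromen-4-one
Product: 20 5,7-dihydroxy-8-[5,7-dihydroxy-2-(4-hydroxyphenyl)-4-oxo-4H-chromen-6-yl]-2-(4-methoxyphenyl)-4H-chromen-4-one
Conditions: BCl3, C6HMe5, CH2Cl2, −78 °C; then MeOH
Reagents that add atoms: none
Why: Lewis-acid debenzylation with pentamethylbenzene as a non-basic benzyl-cation scavenger; at −78 °C the five benzyl ethers are cleaved while the unchelated 4'-methyl ether is left, and the scavenger prevents C-benzylation of the electron-rich rings.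

## Compound list

1 | acacetin, 5,7-dihydroxy-2-(4-methoxyphenyl)-4H-chromen-4-one | COc1ccc(cc1)-c1cc(=O)c2c(O)cc(O)cc2o1 | starting material
2 | 5,7-bis(benzyloxy)-2-(4-methoxyphenyl)-4H-chromen-4-one | COc1ccc(cc1)-c1cc(=O)c2c(OCc3ccccc3)cc(OCc3ccccc3)cc2o1 | intermediate
3 | 5,7-bis(benzyloxy)-8-iodo-2-(4-methoxyphenyl)-4H-chromen-4-one | COc1ccc(cc1)-c1cc(=O)c2c(OCc3ccccc3)cc(OCc3ccccc3)c(I)c2o1 | intermediate
4 | 3,5-bis(benzyloxy)phenol | Oc1cc(OCc2ccccc2)cc(OCc2ccccc2)c1 | starting material
5 | [3,5-bis(benzyloxy)phenoxy]tri(propan-2-yl)silane | CC(C)[Si](Oc1cc(OCc2ccccc2)cc(OCc2ccccc2)c1)(C(C)C)C(C)C | intermediate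
6 | {2,6-bis(benzyloxy)-4-[tri(propan-2-yl)silyloxy]phenyl}lithium | [Li]c1c(OCc2ccccc2)cc(O[Si](C(C)C)(C(C)C)C(C)C)cc1OCc1ccccc1 | intermediate
7 | {3,5-bis(benzyloxy)-4-(4,4,5,5-tetramethyl-1,3,2-dioxaborolan-2-yl)phenoxy}tri(propan-2-yl)silane | CC1(C)OB(OC1(C)C)c1c(OCc2ccccc2)cc(O[Si](C(C)C)(C(C)C)C(C)C)cc1OCc1ccccc1 | intermediate
8 | 5,7-bis(benzyloxy)-8-{2,6-bis(benzyloxy)-4-[tri(propan-2-yl)silyloxy]phenyl}-2-(4-methoxyphenyl)-4H-chromen-4-one | COc1ccc(cc1)-c1cc(=O)c2c(OCc3ccccc3)cc(OCc3ccccc3)c(c2o1)-c1c(OCc2ccccc2)cc(O[Si](C(C)C)(C(C)C)C(C)C)cc1OCc1ccccc1 | intermediate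
9 | 5,7-bis(benzyloxy)-8-[2,6-bis(benzyloxy)-4-hydroxyphenyl]-2-(4-methoxyphenyl)-4H-chromen-4-one | COc1ccc(cc1)-c1cc(=O)c2c(OCc3ccccc3)cc(OCc3ccccc3)c(c2o1)-c1c(OCc2ccccc2)cc(O)cc1OCc1ccccc1 | intermediate
10 | 5,7-bis(benzyloxy)-8-[2,6-bis(benzyloxy)-3-bromo-4-hydroxyphenyl]-2-(4-methoxyphenyl)-4H-chromen-4-one | COc1ccc(cc1)-c1cc(=O)c2c(OCc3ccccc3)cc(OCc3ccccc3)c(c2o1)-c1c(OCc2ccccc2)cc(O)c(Br)c1OCc1ccccc1 | intermediate
11 | 5,7-bis(benzyloxy)-8-[2,6-bis(benzyloxy)-4-hydroxy-3-(trimethylsilyl)phenyl]-2-(4-methoxyphenyl)-4H-chromen-4-one | COc1ccc(cc1)-c1cc(=O)c2c(OCc3ccccc3)cc(OCc3ccccc3)c(c2o1)-c1c(OCc2ccccc2)cc(O)c([Si](C)(C)C)c1OCc1ccccc1 | intermediate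
12 | 3,5-bis(benzyloxy)-4-[5,7-bis(benzyloxy)-2-(4-methoxyphenyl)-4-oxo-4H-chromen-8-yl]-2-(trimethylsilyl)phenyl trifluoromethanesulfonate | COc1ccc(cc1)-c1cc(=O)c2c(OCc3ccccc3)cc(OCc3ccccc3)c(c2o1)-c1c(OCc2ccccc2)cc(OS(=O)(=O)C(F)(F)F)c([Si](C)(C)C)c1OCc1ccccc1 | intermediate
13 | 1-(benzyloxy)-4-ethynylbenzene | C#Cc1ccc(OCc2ccccc2)cc1 | starting material
14 | lithium [4-(benzyloxy)phenyl]acetylide | [Li]C#Cc1ccc(OCc2ccccc2)cc1 | intermediate
15 | 3-[4-(benzyloxy)phenyl]prop-2-ynoic acid | OC(=O)C#Cc1ccc(OCc2ccccc2)cc1 | intermediate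
16 | 5,7-bis(benzyloxy)-8-[2,6-bis(benzyloxy)-3,4-didehydrophenyl]-2-(4-methoxyphenyl)-4H-chromen-4-one (aryne) | COc1ccc(cc1)-c1cc(=O)c2c(OCc3ccccc3)cc(OCc3ccccc3)c(c2o1)C1=C(OCc2ccccc2)C#CC=C1OCc1ccccc1 | intermediate
17 | 1-{2,4-bis(benzyloxy)-3-[5,7-bis(benzyloxy)-2-(4-methoxyphenyl)-4-oxo-4H-chromen-8-yl]-6-hydroxyphenyl}-3-[4-(benzyloxy)phenyl]prop-2-yn-1-one | COc1ccc(cc1)-c1cc(=O)c2c(OCc3ccccc3)cc(OCc3ccccc3)c(c2o1)-c1c(OCc2ccccc2)cc(O)c(C(=O)C#Cc2ccc(OCc3ccccc3)cc2)c1OCc1ccccc1 | intermediate
18 | (2E)-1-{2,4-bis(benzyloxy)-3-[5,7-bis(benzyloxy)-2-(4-methoxyphenyl)-4-oxo-4H-chromen-8-yl]-6-hydroxyphenyl}-3-[4-(benzyloxy)phenyl]-3-(diethylamino)prop-2-en-1-one | COc1ccc(cc1)-c1cc(=O)c2c(OCc3ccccc3)cc(OCc3ccccc3)c(c2o1)-c1c(OCc2ccccc2)cc(O)c(C(=O)/C=C(/N(CC)CC)c2ccc(OCc3ccccc3)cc2)c1OCc1ccccc1 | intermediate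
19 | 5,7-bis(benzyloxy)-8-{5,7-bis(benzyloxy)-2-[4-(benzyloxy)phenyl]-4-oxo-4H-chromen-6-yl}-2-(4-methoxyphenyl)-4H-chromen-4-one | COc1ccc(cc1)-c1cc(=O)c2c(OCc3ccccc3)cc(OCc3ccccc3)c(c2o1)-c1c(OCc2ccccc2)cc2oc(cc(=O)c2c1OCc1ccccc1)-c1ccc(OCc2ccccc2)cc1 | intermediate
20 | 5,7-dihydroxy-8-[5,7-dihydroxy-2-(4-hydroxyphenyl)-4-oxo-4H-chromen-6-yl]-2-(4-methoxyphenyl)-4H-chromen-4-one | COc1ccc(-c2cc(=O)c3c(O)cc(O)c(-c4c(O)cc5oc(-c6ccc(O)cc6)cc(=O)c5c4O)c3o2)cc1 | target

## Step count and least certain steps

Total: 13 steps. Longest linear sequence: 10 steps (from 1 through steps 1, 2, 5, 6, 7, 8, 9, 11, 12, 13; the sequence from 4 is equally long).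

Step 11 (key step). Three things may go wrong:
- the C4a'' aryl anion may be protonated by residual acid or bifluoride before the acyl group migrates, which ends in simple O-arylation;
- the propiolate may lose CO2 at the reaction temperature;
- the product phenoxide may close onto the alkyne in the 5-exo sense while still in the hot, basic mixture.

The aryne is also more crowded than those on which this insertion is established. Fallback: from 9, iodination ortho to the hydroxyl with N-iodosuccinimide (CH2Cl2, −40 °C) gives 5,7-bis(benzyloxy)-8-[2,6-bis(benzyloxy)-4-hydroxy-3-iodophenyl]-2-(4-methoxyphenyl)-4H-chromen-4-one F1. A carbonylative Sonogashira coupling of F1 with alkyne 13 (CO 1 atm, PdCl2(PPh3)2, Et2NH, 60 °C) then forms ynone 17 at the metal, and the amine closes it in the same flask, so the route is rejoined at 19.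

Step 5. The electron-rich, di-ortho-oxygenated boronate may lose boron by protonolysis under aqueous base faster than it transmetalates to the hindered arylpalladium iodide, and the iodide may be reduced. Fallback: from 5, lithiation as in step 4 to 6, then transmetalation with ZnCl2 to chloro{2,6-bis(benzyloxy)-4-[tri(propan-2-yl)silyloxy]phenyl}zinc F2. Negishi coupling of F2 with 3 (Pd2(dba)3, SPhos, THF, 65 °C) runs without water or base and returns to the route at 8.

Step 8. The bromide is flanked by a hydroxyl and a benzyloxy group, so oxidative addition and C–Si reductive elimination may be slow and hydrodebromination may take over. The product may also lose silicon by ipso-protonation of its very electron-rich ring during isolation. Fallback: from 10, O-silylation with hexamethyldisilazane gives the silyl ether 5,7-bis(benzyloxy)-8-[2,6-bis(benzyloxy)-3-bromo-4-(trimethylsilyloxy)phenyl]-2-(4-methoxyphenyl)-4H-chromen-4-one F3. Bromine–lithium exchange with n-BuLi in THF at −100 °C is followed by 1,3 O-to-C silyl migration (retro-Brook) to lithium 3,5-bis(benzyloxy)-4-[5,7-bis(benzyloxy)-2-(4-methoxyphenyl)-4-oxo-4H-chromen-8-yl]-2-(trimethylsilyl)phenoxide F4. Quenching F4 with PhNTf2 gives 12 directly, without isolating 11.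

Step 4. Deprotonation may occur in part at a benzylic CH2 (followed by 1,2-shift of the benzyl group) or next to the silyl ether instead of between the two benzyloxy groups. Fallback: from 4, para-selective bromination of the free phenol with Bu4NBr3 gives 4-bromo-3,5-bis(benzyloxy)phenol F5, from which any ortho isomer is removed at this simple stage. Silylation as in step 3 gives [4-bromo-3,5-bis(benzyloxy)phenoxy]tri(propan-2-yl)silane F6. Bromine–lithium exchange (n-BuLi, THF, −78 °C) fixes the site of metalation and leads through 6 back to 7.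

## Further compounds

F1 | step 11 | 5,7-bis(benzyloxy)-8-[2,6-bis(benzyloxy)-4-hydroxy-3-iodophenyl]-2-(4-methoxyphenyl)-4H-chromen-4-one | COc1ccc(cc1)-c1cc(=O)c2c(OCc3ccccc3)cc(OCc3ccccc3)c(c2o1)-c1c(OCc2ccccc2)cc(O)c(I)c1OCc1ccccc1
F2 | step 5 | chloro{2,6-bis(benzyloxy)-4-[tri(propan-2-yl)silyloxy]phenyl}zinc | Cl[Zn]c1c(OCc2ccccc2)cc(O[Si](C(C)C)(C(C)C)C(C)C)cc1OCc1ccccc1
F3 | step 8 | 5,7-bis(benzyloxy)-8-[2,6-bis(benzyloxy)-3-bromo-4-(trimethylsilyloxy)phenyl]-2-(4-methoxyphenyl)-4H-chromen-4-one | COc1ccc(cc1)-c1cc(=O)c2c(OCc3ccccc3)cc(OCc3ccccc3)c(c2o1)-c1c(OCc2ccccc2)cc(O[Si](C)(C)C)c(Br)c1OCc1ccccc1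
F4 | step 8 | lithium 3,5-bis(benzyloxy)-4-[5,7-bis(benzyloxy)-2-(4-methoxyphenyl)-4-oxo-4H-chromen-8-yl]-2-(trimethylsilyl)phenoxide | COc1ccc(cc1)-c1cc(=O)c2c(OCc3ccccc3)cc(OCc3ccccc3)c(c2o1)-c1c(OCc2ccccc2)cc(O[Li])c([Si](C)(C)C)c1OCc1ccccc1
F5 | step 4 | 4-bromo-3,5-bis(benzyloxy)phenol | Oc1cc(OCc2ccccc2)c(Br)c(OCc2ccccc2)c1
F6 | step 4 | [4-bromo-3,5-bis(benzyloxy)phenoxy]tri(propan-2-yl)silane | CC(C)[Si](Oc1cc(OCc2ccccc2)c(Br)c(OCc2ccccc2)c1)(C(C)C)C(C)C
A1 | alternative 1 | 7-benzyloxy-2-[4-(benzyloxy)phenyl]-6-{4-ethoxy-2-hydroxy-6-[tri(propan-2-yl)silyloxy]phenyl}-5-methoxychromen-4-one | CCOc1cc(O)c(c(O[Si](C(C)C)(C(C)C)C(C)C)c1)-c1c(OCc2ccccc2)cc2oc(-c3ccc(OCc4ccccc4)cc3)cc(=O)c2c1OC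
A2 | alternative 1 | 3-ethoxycyclobut-2-en-1-one | CCOC1=CC(=O)C1
A3 | alternative 1 | 7-benzyloxy-2-[4-(benzyloxy)phenyl]-5-methoxy-6-{[tri(propan-2-yl)silyloxy]ethynyl}chromen-4-one | COc1c(C#CO[Si](C(C)C)(C(C)C)C(C)C)c(OCc2ccccc2)cc2oc(-c3ccc(OCc4ccccc4)cc3)cc(=O)c12
A4 | alternative 2 | 8-{2-[4-(benzyloxy)phenyl]-5,7-dihydroxy-4-oxochromen-6-yl}-7-benzyloxy-5-methoxy-2-(4-methoxyphenyl)chromen-4-one | O=c1cc(-c2ccc(OCc3ccccc3)cc2)oc2cc(O)c(c(O)c12)-c1c(OCc2ccccc2)cc(OC)c2c(=O)cc(-c3ccc(OC)cc3)oc12
A5 | alternative 2 | 7-benzyloxy-5-methoxy-8-[1-methoxy-1,3-bis(trimethylsilyloxy)buta-1,3-dien-2-yl]-2-(4-methoxyphenyl)chromen-4-one (ketene acetal geometry not specified) | C=C(O[Si](C)(C)C)C(=C(OC)O[Si](C)(C)C)c1c(OCc2ccccc2)cc(OC)c2c(=O)cc(-c3ccc(OC)cc3)oc12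
A6 | alternative 2 | 5-bromo-2-[4-(benzyloxy)phenyl]pyran-4-one | O=c1cc(-c2ccc(OCc3ccccc3)cc2)occ1Br
A7 | alternative 3 | 5,7-bis(benzyloxy)-8-{7-benzyloxy-2-[4-(benzyloxy)phenyl]-5-methoxy-4-oxochromen-6-yl}-2-(4-methoxyphenyl)chromen-4-one | COc1ccc(cc1)-c1cc(=O)c2c(OCc3ccccc3)cc(OCc3ccccc3)c(c2o1)-c1c(OCc2ccccc2)cc2oc(-c3ccc(OCc4ccccc4)cc3)cc(=O)c2c1OC
A8 | alternative 3 | 1-{4,6-bis(benzyloxy)-3-{7-benzyloxy-2-[4-(benzyloxy)phenyl]-5-methoxy-4-oxochromen-6-yl}-2-fluorophenyl}-3-(4-methoxyphenyl)propane-1,3-dione | COc1ccc(cc1)C(=O)CC(=O)c1c(OCc2ccccc2)cc(OCc2ccccc2)c(c1F)-c1c(OCc2ccccc2)cc2oc(-c3ccc(OCc4ccccc4)cc3)cc(=O)c2c1OC
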